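**Retrosynthetic overview**

1. Last bond: the oxolane O–C5 bond, closed across the finished ten-membered carbocycle by palladium-catalysed allylic etherification. The hydrate oxygen of the C2 ketone attacks the C15–C4–C5 allyl unit released from a C5 tert-butyl carbonate; both C5 epimers should converge.
2. Enabling feature: the ring oxygen sits on C5, which is allylic to the exocyclic C4=C15 methylene, and its other partner C2 (ketone level) hangs on the central allyl carbon C4 through C3. The 3-methyleneoxolane ring (O, C2, C3, C4, C5) inscribed in the ten-membered ring C1–C10 is therefore an allyl unit trapped by its own transannular carbonyl.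
3. Ten-membered carbocycle: C4–C5 by intramolecular Ni/Cr vinyl iodide–aldehyde coupling, after C1–C2 has been made by indium Barbier allylation with 3-iodobut-3-enal.
4. α-Methylene lactone with C6, C7 and C8: zinc Barbier reaction of a 3-(bromomethyl)butenolide (C6 from (S)-but-3-ene-1,2-diol, ring by metathesis) with 3-(chloromethyl)but-3-enal.
5. Ring order: lactone (step 3), ten-membered carbocycle (step 14), oxolane/hemiketal (step 18).

Key step: step 18

Numbering remark: germacrane numbering is used (ring C1–C10, lactone C11–C13 with C12 the carbonyl, exocyclic methylenes C14 on C10 and C15 on C4).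

Assumption: C2 (compounds 15–21) and C5 (compounds 19–23) are carried as epimer mixtures and are written without configuration in the SMILES; C2 is oxidised in step 17 and C5 is converged in step 18.

**Route**

Step 1
Reactants: 1 (S)-but-3-ene-1,2-diol
Product: 2 (S)-1-[(tert-butyldimethylsilyl)oxy]but-3-en-2-ol
Conditions: TBSCl, imidazole, CH2Cl2, −20 to 0 °C
Reagents that add atoms: tert-butyldimethylsilyl chloride, CC(C)(C)[Si](C)(C)Cl
Why: Silyl ether formation selective for the less hindered primary hydroxyl; the carbinol centre (later C6, S) comes unchanged from the chiral pool.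

Step 2
Reactants: 2 (S)-1-[(tert-butyldimethylsilyl)oxy]but-3-en-2-ol; 3 2-(bromomethyl)prop-2-enoic acid
Product: 4 (S)-1-[(tert-butyldimethylsilyl)oxy]but-3-en-2-yl 2-(bromomethyl)prop-2-enoate
Conditions: DCC, DMAP (cat.), CH2Cl2, 0 °C
Reagents that add atoms: none
Why: Steglich esterification of the secondary allylic alcohol at low temperature, which should leave the allylic bromide and the stereocentre untouched.

Step 3
Reactants: 4 (S)-1-[(tert-butyldimethylsilyl)oxy]but-3-en-2-yl 2-(bromomethyl)prop-2-enoate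
Product: 5 (S)-3-(bromomethyl)-5-{[(tert-butyldimethylsilyl)oxy]methyl}furan-2(5H)-one
Conditions: second-generation Grubbs catalyst (H2IMes)(PCy3)Cl2Ru=CHPh (5 mol %), CH2Cl2, 40 °C
Reagents that add atoms: none
Why: Ring-closing metathesis of the vinyl/acrylate diene should give the α-substituted butenolide with loss of ethene; C6 is not involved.

Step 4
Reactants: 6 3-chloro-2-(chloromethyl)prop-1-ene
Product: 7 3-(chloromethyl)but-3-en-1-ol
Conditions: In powder, NaI (cat.), 37 % aq. HCHO, THF/H2O 1:1, 25 °C, excess 6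
Reagents that add atoms: formaldehyde, C=O
Why: Indium-mediated Barbier allylation of formaldehyde in water; the excess of dichloride should hold the reaction at mono-allylation.

Step 5
Reactants: 7 3-(chloromethyl)but-3-en-1-ol
Product: 8 3-(chloromethyl)but-3-enal
Conditions: Dess–Martin periodinane, NaHCO3, CH2Cl2, 0 °C, used crude
Reagents that add atoms: none
Why: Buffered Dess–Martin oxidation should give the β,γ-unsaturated aldehyde without migration of the double bond.

Step 6
Reactants: 5 (S)-3-(bromomethyl)-5-{[(tert-butyldimethylsilyl)oxy]methyl}furan-2(5H)-one; 8 3-(chloromethyl)but-3-enal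
Product: 9 (4R,5S)-5-{[(tert-butyldimethylsilyl)oxy]methyl}-4-[(1S)-3-(chloromethyl)-1-hydroxybut-3-en-1-yl]-3-methylideneoxolan-2-one
Conditions: Zn dust, THF/sat. aq. NH4Cl 2:1, 0 to 25 °C
Reagents that add atoms: none
Why: Zinc Barbier allylation with allylic transposition (SE2') forms C7–C8 and the exocyclic C11=C13 methylene; the aldehyde should add anti to the C6 substituent (7R, trans lactone) and, through a closed chair transition state with the ring-locked allyl geometry, give 8S, while the allylic chloride stays inert to zinc.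

Step 7
Reactants: 9 Barbier adduct (6S,7R,8S); 10 (E)-2-methylbut-2-enoyl chloride
Product: 11 (1S)-1-[(2S,3R)-2-{[(tert-butyldimethylsilyl)oxy]methyl}-4-methylidene-5-oxooxolan-3-yl]-3-(chloromethyl)but-3-en-1-yl (E)-2-methylbut-2-enoate
Conditions: pyridine, DMAP (cat.), CH2Cl2, 0 to 25 °C
Reagents that add atoms: none
Why: DMAP-catalysed acylation of the C8 hydroxyl under weakly basic conditions, which should avoid translactonisation to the 8,12-olide and keep the E geometry of the tiglate.

Step 8
Reactants: 12 but-3-yn-1-ol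
Product: 13 3-iodobut-3-en-1-ol
Conditions: NaI, Me3SiCl, H2O (0.5 equiv), MeCN, 25 °C
Reagents that add atoms: sodium iodide, [Na+].[I-]
Why: Markovnikov hydroiodination of the terminal alkyne by hydrogen iodide made in the flask gives the 2-iodoalkene.

Step 9
Reactants: 13 3-iodobut-3-en-1-ol
Product: 14 3-iodobut-3-enal
Conditions: Dess–Martin periodinane, NaHCO3, CH2Cl2, 0 °C, used at once
Reagents that add atoms: none
Why: Buffered Dess–Martin oxidation; the labile β,γ-unsaturated aldehyde is not stored.

Step 10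
Reactants: 11 tiglate with allylic chloride; 14 3-iodobut-3-enal
Product: 15 (1S)-1-[(2S,3R)-2-{[(tert-butyldimethylsilyl)oxy]methyl}-4-methylidene-5-oxooxolan-3-yl]-5-hydroxy-7-iodo-3-methylideneoct-7-en-1-yl (E)-2-methylbut-2-enoate (C2 epimer mixture)
Conditions: In powder, NaI (cat.), DMF, 25 °C
Reagents that add atoms: none
Why: Indium-mediated Barbier allylation forms C1–C2 chemoselectively at the aldehyde in the presence of lactone, esters and vinyl iodide; the new C2 carbinol is unselective and is oxidised later.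

Step 11
Reactants: 15 homoallylic alcohol (C2 epimer mixture)
Product: 16 C2 tert-butyldiphenylsilyl ether of 15
Conditions: TBDPSCl, imidazole, DMAP (cat.), DMF, 25 °C
Reagents that add atoms: tert-butyldiphenylsilyl chloride, CC(C)(C)[Si](Cl)(c1ccccc1)c1ccccc1
Why: Silylation masks the future ketone carbon as a robust secondary silyl ether that survives the next four steps.

Step 12
Reactants: 16 bis-silyl ether
Product: 17 primary alcohol at C5 (C2 silyl ether kept)
Conditions: HF·pyridine, pyridine, THF, 0 °C
Reagents that add atoms: none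
Why: Buffered HF·pyridine should cleave the primary tert-butyldimethylsilyl ether selectively over the secondary tert-butyldiphenylsilyl ether.

Step 13
Reactants: 17 primary alcohol
Product: 18 C5 aldehyde bearing the 2-iodoallyl terminus
Conditions: Dess–Martin periodinane, NaHCO3, CH2Cl2, 0 °C
Reagents that add atoms: none
Why: Buffered Dess–Martin oxidation should give the α-acyloxy aldehyde without epimerising C6.

Step 14
Reactants: 18 iodo aldehyde
Product: 19 (6S,7R,8S)-2-[(tert-butyldiphenylsilyl)oxy]-5-hydroxy-8-[(E)-2-methylbut-2-enoyloxy]germacra-4(15),10(14),11(13)-trien-12,6-olide (C2 and C5 epimer mixture)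
Conditions: CrCl2 (8 equiv), NiCl2 (2 mol %), DMSO, 25 °C, 2 mM
Reagents that add atoms: none
Why: Intramolecular Nozaki–Hiyama–Kishi vinyl iodide–aldehyde coupling at high dilution should close the ten-membered carbocycle at C4–C5 chemoselectively at the aldehyde; C5 forms as an epimer mixture, which does not matter.

Step 15
Reactants: 19 macrocyclic allylic alcohol
Product: 20 C5 tert-butyl carbonate of 19
Conditions: Boc2O, DMAP (cat.), Et3N, CH2Cl2, 25 °C
Reagents that add atoms: di-tert-butyl dicarbonate, CC(C)(C)OC(=O)OC(=O)OC(C)(C)C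
Why: DMAP-catalysed carbonate formation turns both C5 epimers into ionisable allylic carbonates; tert-butyl is chosen so that ionisation releases non-nucleophilic tert-butoxide.

Step 16
Reactants: 20 silyl ether carbonate
Product: 21 (6S,7R,8S)-5-[(tert-butoxycarbonyl)oxy]-2-hydroxy-8-[(E)-2-methylbut-2-enoyloxy]germacra-4(15),10(14),11(13)-trien-12,6-olide (C2 and C5 epimer mixture)
Conditions: TBAF, AcOH, THF, 0 to 25 °C
Reagents that add atoms: none
Why: Acetic-acid-buffered fluoride desilylation should free the C2 hydroxyl without touching carbonate, tiglate or α-methylene lactone.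

Step 17
Reactants: 21 C2 alcohol
Product: 22 (6S,7R,8S)-5-[(tert-butoxycarbonyl)oxy]-8-[(E)-2-methylbut-2-enoyloxy]-2-oxogermacra-4(15),10(14),11(13)-trien-12,6-olide (C5 epimer mixture)
Conditions: Dess–Martin periodinane, NaHCO3, CH2Cl2, 0 °C
Reagents that add atoms: none
Why: Neutral Dess–Martin oxidation should give the doubly β,γ-unsaturated ketone without conjugation and erases the C2 mixture.

Step 18
Reactants: 22 macrocyclic keto carbonate (C5 epimer mixture)
Product: 24 (2S,5S,6S,7R,8S)-2,5-epoxy-2-hydroxy-8-[(E)-2-methylbut-2-enoyloxy]germacra-4(15),10(14),11(13)-trien-12,6-olide (target), via allylpalladium hydrate oxyanion complex 23 (not isolated)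
Conditions: Pd(PPh3)4 (5 mol %), THF/H2O 20:1, 25 °C
Reagents that add atoms: water, O
Why: Proposed new method: zerovalent palladium ionises either C5 epimer of the allylic tert-butyl carbonate to the cationic η3-allyl complex spanning C15–C4–C5 (CO2 and tert-butoxide leave), tert-butoxide and water turn the transannular C2 ketone into its hydrate oxyanion (complex 23), and this oxygen attacks C5 on the face opposite palladium to close the oxolane; the closest known reaction types are palladium-catalysed allylic etherification by hemiacetal oxyanions (tandem hemiacetal/Tsuji–Trost) and the ring-closing alkoxide attack of palladium–trimethylenemethane cycloadditions to carbonyl compounds, which builds the same 3-methyleneoxolane on a 2-substituted allyl. One ring is closed, the five-membered O–C2–C3–C4–C5 ring, transannularly across the ten-membered carbocycle by C–O bond formation at the allyl terminus C5 with the tether on the central allyl carbon (endo with respect to the allyl unit). C5 is set under Curtin–Hammett control: the complexes from the two carbonate epimers interconvert by η3–η1–η3 slippage at the unsubstituted C15 terminus, and the C2 oxygen is expected to reach C5 on the face syn to the C6–O bond (palladium on the open face anti to it), which keeps H5 anti to H6 and gives 5S; C2 is set by the bridge itself, because the oxygen can only span C2 and C5 cis, so the hydroxyl ends outside (2S) and stays correctable through hemiketal opening. The step needs attack at C5 and not at C15, secured because attack at C15 would leave C4=C5 as a bridgehead olefin (E in a ten- or eleven-membered ring), and O-alkylation rather than C-alkylation or elimination, secured by the weakly basic aqueous medium in which the hydrate and not an enolate is the nucleophile.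

**Compound list**

1 | (S)-but-3-ene-1,2-diol | C=C[C@H](O)CO | starting material
2 | (S)-1-[(tert-butyldimethylsilyl)oxy]but-3-en-2-ol | C=C[C@H](O)CO[Si](C)(C)C(C)(C)C | intermediate
3 | 2-(bromomethyl)prop-2-enoic acid | C=C(CBr)C(=O)O | starting material
4 | (S)-1-[(tert-butyldimethylsilyl)oxy]but-3-en-2-yl 2-(bromomethyl)prop-2-enoate | C=C[C@H](OC(=O)C(=C)CBr)CO[Si](C)(C)C(C)(C)C | intermediate
5 | (S)-3-(bromomethyl)-5-{[(tert-butyldimethylsilyl)oxy]methyl}furan-2(5H)-one | O=C1O[C@H](CO[Si](C)(C)C(C)(C)C)C=C1CBr | intermediate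
6 | 3-chloro-2-(chloromethyl)prop-1-ene | C=C(CCl)CCl | starting material
7 | 3-(chloromethyl)but-3-en-1-ol | OCCC(=C)CCl | intermediate
8 | 3-(chloromethyl)but-3-enal | O=CCC(=C)CCl | intermediate
9 | (4R,5S)-5-{[(tert-butyldimethylsilyl)oxy]methyl}-4-[(1S)-3-(chloromethyl)-1-hydroxybut-3-en-1-yl]-3-methylideneoxolan-2-one | ClCC(=C)C[C@H](O)[C@H]1C(=C)C(=O)O[C@@H]1CO[Si](C)(C)C(C)(C)C | intermediate
10 | (E)-2-methylbut-2-enoyl chloride (tigloyl chloride) | ClC(=O)/C(C)=C/C | starting material
11 | (1S)-1-[(2S,3R)-2-{[(tert-butyldimethylsilyl)oxy]methyl}-4-methylidene-5-oxooxolan-3-yl]-3-(chloromethyl)but-3-en-1-yl (E)-2-methylbut-2-enoate | ClCC(=C)C[C@H](OC(=O)/C(C)=C/C)[C@H]1C(=C)C(=O)O[C@@H]1CO[Si](C)(C)C(C)(C)C | intermediate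
12 | but-3-yn-1-ol | C#CCCO | starting material
13 | 3-iodobut-3-en-1-ol | C=C(I)CCO | intermediate
14 | 3-iodobut-3-enal | C=C(I)CC=O | intermediate
15 | (1S)-1-[(2S,3R)-2-{[(tert-butyldimethylsilyl)oxy]methyl}-4-methylidene-5-oxooxolan-3-yl]-5-hydroxy-7-iodo-3-methylideneoct-7-en-1-yl (E)-2-methylbut-2-enoate, C2 epimers | C=C(I)CC(O)CC(=C)C[C@H](OC(=O)/C(C)=C/C)[C@H]1C(=C)C(=O)O[C@@H]1CO[Si](C)(C)C(C)(C)C | intermediate
16 | 5-O-tert-butyldiphenylsilyl ether of 15 (octenyl numbering), C2 epimers | C=C(I)CC(O[Si](c1ccccc1)(c1ccccc1)C(C)(C)C)CC(=C)C[C@H](OC(=O)/C(C)=C/C)[C@H]1C(=C)C(=O)O[C@@H]1CO[Si](C)(C)C(C)(C)C | intermediate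
17 | 16 with the oxolane 2-(hydroxymethyl) group free, C2 epimers | C=C(I)CC(O[Si](c1ccccc1)(c1ccccc1)C(C)(C)C)CC(=C)C[C@H](OC(=O)/C(C)=C/C)[C@H]1C(=C)C(=O)O[C@@H]1CO | intermediate
18 | corresponding oxolane-2-carbaldehyde (C5 aldehyde), C2 epimers | C=C(I)CC(O[Si](c1ccccc1)(c1ccccc1)C(C)(C)C)CC(=C)C[C@H](OC(=O)/C(C)=C/C)[C@H]1C(=C)C(=O)O[C@@H]1C=O | intermediate
19 | (6S,7R,8S)-2-[(tert-butyldiphenylsilyl)oxy]-5-hydroxy-8-[(E)-2-methylbut-2-enoyloxy]germacra-4(15),10(14),11(13)-trien-12,6-olide, C2 and C5 epimers | C=C1C[C@H](OC(=O)/C(C)=C/C)[C@H]2C(=C)C(=O)O[C@@H]2C(O)C(=C)CC(O[Si](c3ccccc3)(c3ccccc3)C(C)(C)C)C1 | intermediate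
20 | 5-O-tert-butoxycarbonyl derivative of 19, C2 and C5 epimers | C=C1C[C@H](OC(=O)/C(C)=C/C)[C@H]2C(=C)C(=O)O[C@@H]2C(OC(=O)OC(C)(C)C)C(=C)CC(O[Si](c3ccccc3)(c3ccccc3)C(C)(C)C)C1 | intermediate
21 | (6S,7R,8S)-5-[(tert-butoxycarbonyl)oxy]-2-hydroxy-8-[(E)-2-methylbut-2-enoyloxy]germacra-4(15),10(14),11(13)-trien-12,6-olide, C2 and C5 epimers | C=C1C[C@H](OC(=O)/C(C)=C/C)[C@H]2C(=C)C(=O)O[C@@H]2C(OC(=O)OC(C)(C)C)C(=C)CC(O)C1 | intermediate
22 | (6S,7R,8S)-5-[(tert-butoxycarbonyl)oxy]-8-[(E)-2-methylbut-2-enoyloxy]-2-oxogermacra-4(15),10(14),11(13)-trien-12,6-olide, C5 epimers | C=C1C[C@H](OC(=O)/C(C)=C/C)[C@H]2C(=C)C(=O)O[C@@H]2C(OC(=O)OC(C)(C)C)C(=C)CC(=O)C1 | intermediate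
23 | η3-allylpalladium cation (divalent palladium, C15–C4–C5) with the C2 hydrate oxyanion, drawn as the η1-C15 form without phosphines | C=C1C[C@H](OC(=O)/C(C)=C/C)[C@H]2C(=C)C(=O)O[C@@H]2C=C(C[Pd+])CC(O)([O-])C1 | intermediate
24 | (2S,5S,6S,7R,8S)-2,5-epoxy-2-hydroxy-8-[(E)-2-methylbut-2-enoyloxy]germacra-4(15),10(14),11(13)-trien-12,6-olide | C=C1C[C@H](OC(=O)/C(C)=C/C)[C@H]2C(=C)C(=O)O[C@@H]2[C@H]2O[C@@](O)(C1)CC2=C | target

**Step count and risks**

Total: 18 steps (fragment steps 1–5 and 8–9 included). Longest linear sequence: 14 steps (1, 2, 3, 6, 7, 10–18).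

Steps most likely to fail:

1. Step 18 (proposed new method). The hydrate may lose to proton loss from the allyl complex (dienone formation), the oxygen may attack the exocyclic C15 terminus, or it may attack the wrong face of C5. The fallback uses known chemistry, sets out from 19 and comes back at 24. Compound 19 is desilylated with TBAF/AcOH to the 2,5-diol F1. Both carbinols are oxidised with Dess–Martin periodinane to the 2,5-dione F2. Luche reduction (NaBH4, CeCl3·7H2O, MeOH, −78 °C) should reduce only the conjugated C5 ketone, with Felkin–Anh approach anti to the C6–O bond, to the 5S-hydroxy ketone F3. F3 should close spontaneously onto the C2 ketone to give 24; the oxolane is then closed at O–C2.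

2. Step 14. Intermolecular coupling (oligomers) or protodehalogenation may outrun closure of the strained ten-membered ring. The fallback closes the ring at C1–C2 by an allylchromium–aldehyde addition instead; it sets out from 11 and 13 and comes back at 21. Compound 11 is desilylated (HF·pyridine) to the primary alcohol F4 and oxidised (Dess–Martin periodinane) to the aldehyde F5. Compound 13 is silylated (TBSCl, imidazole) to the iodoalkene silyl ether F6, which iodine–magnesium exchange (iPrMgCl·LiCl) and ZnCl2 convert into the alkenylzinc chloride F7. F7 adds to F5 to give the allylic alcohol F8 (C5 epimers), which Boc2O/DMAP converts into the carbonate F9. HF·pyridine gives the primary alcohol F10 and Dess–Martin periodinane the aldehyde F11. CrCl2 in THF/DMF at high dilution then joins the allylic chloride to the aldehyde and gives 21.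

3. Step 6. The Barbier addition may run through an open instead of a closed transition state and deliver the wrong C8 configuration. The fallback sets out from 5 and 8 and comes back at 11. If the same reaction gives mainly the 8R adduct F12, Mitsunobu esterification with (E)-2-methylbut-2-enoic acid (PPh3, DIAD, THF) installs the tiglate with inversion at C8 and gives 11 directly, replacing step 7.

**Further compounds**

F1 | step 18 | (6S,7R,8S)-2,5-dihydroxy-8-[(E)-2-methylbut-2-enoyloxy]germacra-4(15),10(14),11(13)-trien-12,6-olide, C2 and C5 epimers | C=C1C[C@H](OC(=O)/C(C)=C/C)[C@H]2C(=C)C(=O)O[C@@H]2C(O)C(=C)CC(O)C1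
F2 | step 18 | (6S,7R,8S)-8-[(E)-2-methylbut-2-enoyloxy]-2,5-dioxogermacra-4(15),10(14),11(13)-trien-12,6-olide | C=C1C[C@H](OC(=O)/C(C)=C/C)[C@H]2C(=C)C(=O)O[C@@H]2C(=O)C(=C)CC(=O)C1
F3 | step 18 | (5S,6S,7R,8S)-5-hydroxy-8-[(E)-2-methylbut-2-enoyloxy]-2-oxogermacra-4(15),10(14),11(13)-trien-12,6-olide | C=C1C[C@H](OC(=O)/C(C)=C/C)[C@H]2C(=C)C(=O)O[C@@H]2[C@@H](O)C(=C)CC(=O)C1
F4 | step 14 | (1S)-3-(chloromethyl)-1-[(2S,3R)-2-(hydroxymethyl)-4-methylidene-5-oxooxolan-3-yl]but-3-en-1-yl (E)-2-methylbut-2-enoate | ClCC(=C)C[C@H](OC(=O)/C(C)=C/C)[C@H]1C(=C)C(=O)O[C@@H]1CO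
F5 | step 14 | (1S)-3-(chloromethyl)-1-[(2S,3R)-2-formyl-4-methylidene-5-oxooxolan-3-yl]but-3-en-1-yl (E)-2-methylbut-2-enoate | ClCC(=C)C[C@H](OC(=O)/C(C)=C/C)[C@H]1C(=C)C(=O)O[C@@H]1C=O
F6 | step 14 | tert-butyl[(3-iodobut-3-en-1-yl)oxy]dimethylsilane | C=C(I)CCO[Si](C)(C)C(C)(C)C
F7 | step 14 | {4-[(tert-butyldimethylsilyl)oxy]but-1-en-2-yl}zinc chloride | C=C([Zn]Cl)CCO[Si](C)(C)C(C)(C)C
F8 | step 14 | allylic alcohol from F5 and F7 (C5 hydroxyl, C5 epimers; C2 as primary silyl ether) | ClCC(=C)C[C@H](OC(=O)/C(C)=C/C)[C@H]1C(=C)C(=O)O[C@@H]1C(O)C(=C)CCO[Si](C)(C)C(C)(C)C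
F9 | step 14 | C5 tert-butyl carbonate of F8 | ClCC(=C)C[C@H](OC(=O)/C(C)=C/C)[C@H]1C(=C)C(=O)O[C@@H]1C(OC(=O)OC(C)(C)C)C(=C)CCO[Si](C)(C)C(C)(C)C
F10 | step 14 | primary alcohol from F9 (C2 hydroxyl) | ClCC(=C)C[C@H](OC(=O)/C(C)=C/C)[C@H]1C(=C)C(=O)O[C@@H]1C(OC(=O)OC(C)(C)C)C(=C)CCO
F11 | step 14 | C2 aldehyde from F10 | ClCC(=C)C[C@H](OC(=O)/C(C)=C/C)[C@H]1C(=C)C(=O)O[C@@H]1C(OC(=O)OC(C)(C)C)C(=C)CC=O
F12 | step 6 | (4R,5S)-5-{[(tert-butyldimethylsilyl)oxy]methyl}-4-[(1R)-3-(chloromethyl)-1-hydroxybut-3-en-1-yl]-3-methylideneoxolan-2-one | ClCC(=C)C[C@@H](O)[C@H]1C(=C)C(=O)O[C@@H]1CO[Si](C)(C)C(C)(C)C
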